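**Strategy.** The flavanone ring is made last, from a fully elaborated salicylaldehyde and an aryl acetylene. The key step exploits the C8a phenol (O1) ortho to the formyl carbon C4 on ring A: O1 first directs rhodium into the aldehyde C–H bond so that the alkyne is hydroacylated (C3–C4), then closes ring C by oxa-Michael addition (O1–C2) under a cinchona catalyst that sets C2. Its precursor carries the complete C8 side chain, built by a rhodium-catalysed asymmetric alkenyl conjugate addition to a chalcone (C3'), a Corey–Bakshi–Shibata reduction (C1') and an asymmetric propargylation (C7').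

Key step: step 13

Remark: the four building blocks (the hydroxyphenylpropanoate, the dihydroxymethoxyacetophenone, the silyloxybenzaldehyde and the silyloxyphenylacetylene) are taken as purchasable. Positions follow chroman-4-one numbering (O1, C2 to C8a); the C8 side chain is C1' to C9' counted from the ring. TBS = tert-butyldimethylsilyl, TES = triethylsilyl, R* = (1S,3R,4E,7S)-1,7-bis(triethylsilyloxy)-3,9-bis[4-(tert-butyldimethylsilyloxy)phenyl]non-4-en-1-yl.

**Step 1**
Reactants: 1 methyl 3-(4-hydroxyphenyl)propanoate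
Product: 2 methyl 3-[4-(tert-butyldimethylsilyloxy)phenyl]propanoate
Conditions: TBSCl, imidazole, DMF, rt
Reagents that add atoms: tert-butyldimethylsilyl chloride, CC(C)(C)[Si](C)(C)Cl
Why: Silylation of a phenol with a silyl chloride and imidazole is routine and leaves the ester untouched.

**Step 2**
Reactants: 2 methyl 3-[4-(tert-butyldimethylsilyloxy)phenyl]propanoate
Product: 3 3-[4-(tert-butyldimethylsilyloxy)phenyl]propanal
Conditions: iBu2AlH (1.05 equiv), CH2Cl2, −78 °C; KNaC4H4O6 (aq)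
Reagents that add atoms: none
Why: Partial ester reduction with iBu2AlH at low temperature should stop at the aluminium hemiacetal, which gives the aldehyde on work-up.

**Step 3**
Reactants: 3 3-[4-(tert-butyldimethylsilyloxy)phenyl]propanal
Product: 4 (3S)-1-[4-(tert-butyldimethylsilyloxy)phenyl]hex-5-yn-3-ol
Conditions: allenylboronic acid pinacol ester, (R)-3,3'-bis(2,4,6-triisopropylphenyl)-1,1'-binaphthyl-2,2'-diyl hydrogen phosphate (5 mol%), 4 Å MS, toluene, −20 °C
Reagents that add atoms: allenylboronic acid pinacol ester, C=C=CB1OC(C)(C)C(C)(C)O1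
Why: Chiral phosphoric acid-catalysed propargylboration through a closed six-membered SE2' transition state; the (R)-acid should direct the allenyl group to the Re face of the aldehyde, which gives the 3S carbinol.

**Step 4**
Reactants: 4 (3S)-1-[4-(tert-butyldimethylsilyloxy)phenyl]hex-5-yn-3-ol
Product: 5 tert-butyldimethyl{4-[(3S)-3-(triethylsilyloxy)hex-5-yn-1-yl]phenoxy}silane
Conditions: TESCl, imidazole, DMF, 0 °C → rt
Reagents that add atoms: chlorotriethylsilane, CC[Si](Cl)(CC)CC
Why: Standard silylation of a secondary alcohol; the triethylsilyl ether is chosen so that it falls off easily in the final buffered fluoride step.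

**Step 5**
Reactants: 6 1-(2,6-dihydroxy-4-methoxyphenyl)ethan-1-one
Product: 7 1-[2,6-bis(allyloxy)-4-methoxyphenyl]ethan-1-one
Conditions: allyl bromide (3 equiv), K2CO3, DMF, 60 °C
Reagents that add atoms: allyl bromide, C=CCBr
Why: Williamson etherification; excess reagent and heat should alkylate both hydrogen-bonded phenols, which are equivalent by symmetry.

**Step 6**
Reactants: 7 1-[2,6-bis(allyloxy)-4-methoxyphenyl]ethan-1-one; 8 4-(tert-butyldimethylsilyloxy)benzaldehyde
Product: 11 (E)-1-[2,6-bis(allyloxy)-4-methoxyphenyl]-3-[4-(tert-butyldimethylsilyloxy)phenyl]prop-2-en-1-one, via lithium aldolate 9 (not isolated), via β-mesyloxy ketone 10 (not isolated)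
Conditions: LiN(SiMe3)2, THF, −78 °C; 8; then MsCl, Et3N, −78 °C → rt
Reagents that add atoms: none
Why: Directed aldol addition of the kinetic lithium enolate, then mesylation and E1cB elimination, should give the E-chalcone without the hydroxide that would cleave the aryl silyl ether.

**Step 7**
Reactants: 5 tert-butyldimethyl{4-[(3S)-3-(triethylsilyloxy)hex-5-yn-1-yl]phenoxy}silane; 11 (E)-1-[2,6-bis(allyloxy)-4-methoxyphenyl]-3-[4-(tert-butyldimethylsilyloxy)phenyl]prop-2-en-1-one
Product: 13 (3R,4E,7S)-1-[2,6-bis(allyloxy)-4-methoxyphenyl]-3,9-bis[4-(tert-butyldimethylsilyloxy)phenyl]-7-(triethylsilyloxy)non-4-en-1-one, via alkenylzirconocene 12 (not isolated)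
Conditions: Cp2Zr(H)Cl, THF, rt; then 11, [Rh(cod)(MeCN)2]BF4 (5 mol%), (S)-BINAP (6 mol%), THF, rt; NH4Cl (aq)
Reagents that add atoms: none
Why: Syn hydrozirconation places zirconium on the terminal carbon and fixes the E-alkene, and rhodium/BINAP-catalysed asymmetric 1,4-addition of the alkenyl group to the E-enone sets C3'; the (S)-ligand is chosen by analogy with the known sense of induction for E-configured acyclic enones and should give 3R.

**Step 8**
Reactants: 13 (3R,4E,7S)-1-[2,6-bis(allyloxy)-4-methoxyphenyl]-3,9-bis[4-(tert-butyldimethylsilyloxy)phenyl]-7-(triethylsilyloxy)non-4-en-1-one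
Product: 14 (1S,3R,4E,7S)-1-[2,6-bis(allyloxy)-4-methoxyphenyl]-3,9-bis[4-(tert-butyldimethylsilyloxy)phenyl]-7-(triethylsilyloxy)non-4-en-1-ol
Conditions: (R)-2-methyl-CBS-oxazaborolidine (0.5 equiv), catecholborane, toluene, −40 → −20 °C; MeOH
Reagents that add atoms: none
Why: Corey–Bakshi–Shibata reduction; with the di-ortho-substituted aryl group as the large substituent the (R)-catalyst should deliver hydride to the face that gives the 1S alcohol, and catecholborane should not hydroborate the alkenes at this temperature.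

**Step 9**
Reactants: 14 (1S,3R,4E,7S)-1-[2,6-bis(allyloxy)-4-methoxyphenyl]-3,9-bis[4-(tert-butyldimethylsilyloxy)phenyl]-7-(triethylsilyloxy)non-4-en-1-ol
Product: 15 (1S,3R,4E,7S)-1-[2,6-bis(allyloxy)-4-methoxyphenyl]-1,7-bis(triethylsilyloxy)-3,9-bis[4-(tert-butyldimethylsilyloxy)phenyl]non-4-ene
Conditions: TESCl, imidazole, DMAP (cat.), DMF, 0 °C → rt
Reagents that add atoms: chlorotriethylsilane, CC[Si](Cl)(CC)CC
Why: Silylation under basic, non-ionising conditions protects the acid-labile, electron-rich benzylic alcohol without touching the C1' configuration.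

**Step 10**
Reactants: 15 (1S,3R,4E,7S)-1-[2,6-bis(allyloxy)-4-methoxyphenyl]-1,7-bis(triethylsilyloxy)-3,9-bis[4-(tert-butyldimethylsilyloxy)phenyl]non-4-ene
Product: 16 5-methoxy-2-R*-benzene-1,3-diol
Conditions: Pd(PPh3)4 (5 mol%), morpholine, THF, rt, argon
Reagents that add atoms: none
Why: Tsuji–Trost deallylation: zerovalent palladium ionises the aryl allyl ethers and morpholine traps the π-allyl complex, under neutral conditions that should leave all silyl ethers and the internal alkene intact.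

**Step 11**
Reactants: 16 5-methoxy-2-R*-benzene-1,3-diol
Product: 17 2,4-dihydroxy-6-methoxy-3-R*-benzaldehyde
Conditions: MgCl2, Et3N, (CH2O)n, THF, 65 °C; NH4Cl (aq)
Reagents that add atoms: paraformaldehyde (as formaldehyde), C=O
Why: Casnati–Skattebøl ortho-formylation: the magnesium phenoxide delivers formaldehyde only ortho to a free phenol, the two open ring positions are equivalent by symmetry, and the first formyl group deactivates the ring against a second one.

**Step 12**
Reactants: 17 2,4-dihydroxy-6-methoxy-3-R*-benzaldehyde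
Product: 18 4-(tert-butyldimethylsilyloxy)-2-hydroxy-6-methoxy-3-R*-benzaldehyde
Conditions: TBSCl (1.1 equiv), imidazole, CH2Cl2, 0 °C
Reagents that add atoms: tert-butyldimethylsilyl chloride, CC(C)(C)[Si](C)(C)Cl
Why: The 4-OH para to the aldehyde is more acidic and not hydrogen-bonded to the formyl group, so it should be silylated selectively while the chelated 2-OH stays free.

**Step 13**
Reactants: 18 4-(tert-butyldimethylsilyloxy)-2-hydroxy-6-methoxy-3-R*-benzaldehyde; 19 tert-butyl(4-ethynylphenoxy)dimethylsilane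
Product: 21 (2S)-7-(tert-butyldimethylsilyloxy)-2-[4-(tert-butyldimethylsilyloxy)phenyl]-5-methoxy-8-R*-chroman-4-one, via 2'-hydroxychalcone 20 (not isolated)
Conditions: [Rh(cod)Cl]2 (2.5 mol%), dppf [Fe(C5H4PPh2)2] (5 mol%), Na2CO3 (5 mol%), toluene, 80 °C; then 1-[3,5-bis(trifluoromethyl)phenyl]-3-(6'-methoxycinchonan-9-yl)thiourea (20 mol%, 9-epi-quinidine or 9-epi-quinine series, pseudoenantiomer chosen for 2S), 0 °C → rt
Reagents that add atoms: none
Why: This is rhodium-catalysed alkyne hydroacylation in tandem with a cinchona-catalysed intramolecular oxa-Michael addition, the sequence known for salicylaldehydes and alkynes giving chroman-4-ones: the phenoxide O1 and the formyl oxygen chelate monovalent rhodium, the formyl C–H adds oxidatively, the terminal alkyne inserts into Rh–H with rhodium on the terminal carbon, and acyl–alkenyl reductive elimination forms C3–C4 of the (E)-2'-hydroxychalcone 20. The same O1 then adds to the enone β-carbon in a 6-endo-trig closure that forms O1–C2 and the pyranone ring. C2 is the only new stereocentre and lies too far from C1', C3' and C7' for substrate control, so it is set by the cinchona-derived thiourea, whose quinuclidine nitrogen guides the phenol while the thiourea binds the enone carbonyl; the route is written for the series that favours the 2S face. The linear E-enone is secured by the terminal aryl alkyne, chemoselectivity over the internal C4'=C5' alkene by the much faster insertion of alkynes, and site selectivity by the fact that only O1 is free and ortho to the formyl group, O7 being silylated. The closure is run cold and without strong base because the oxa-Michael step is reversible.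

**Step 14**
Reactants: 21 (2S)-7-(tert-butyldimethylsilyloxy)-2-[4-(tert-butyldimethylsilyloxy)phenyl]-5-methoxy-8-R*-chroman-4-one
Product: 22 (2S)-7-hydroxy-8-[(1S,3R,4E,7S)-1,7-dihydroxy-3,9-bis(4-hydroxyphenyl)non-4-en-1-yl]-2-(4-hydroxyphenyl)-5-methoxychroman-4-one (CNP0415883.1)
Conditions: Bu4NF/AcOH (1:1, excess), THF, 0 → 35 °C
Reagents that add atoms: none
Why: Buffered fluoride desilylation should cleave the four aryl TBS and two alkyl TES ethers without base strong enough to open the flavanone (which would scramble C2) or acid strong enough to ionise the benzylic C1'–O bond.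

**Compound list**

1 | methyl 3-(4-hydroxyphenyl)propanoate | COC(=O)CCc1ccc(O)cc1 | starting material
2 | methyl 3-[4-(tert-butyldimethylsilyloxy)phenyl]propanoate | COC(=O)CCc1ccc(O[Si](C)(C)C(C)(C)C)cc1 | intermediate
3 | 3-[4-(tert-butyldimethylsilyloxy)phenyl]propanal | O=CCCc1ccc(O[Si](C)(C)C(C)(C)C)cc1 | intermediate
4 | (3S)-1-[4-(tert-butyldimethylsilyloxy)phenyl]hex-5-yn-3-ol | C#CC[C@@H](O)CCc1ccc(O[Si](C)(C)C(C)(C)C)cc1 | intermediate
5 | tert-butyldimethyl{4-[(3S)-3-(triethylsilyloxy)hex-5-yn-1-yl]phenoxy}silane | C#CC[C@@H](O[Si](CC)(CC)CC)CCc1ccc(O[Si](C)(C)C(C)(C)C)cc1 | intermediate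
6 | 1-(2,6-dihydroxy-4-methoxyphenyl)ethan-1-one | CC(=O)c1c(O)cc(OC)cc1O | starting material
7 | 1-[2,6-bis(allyloxy)-4-methoxyphenyl]ethan-1-one | CC(=O)c1c(OCC=C)cc(OC)cc1OCC=C | intermediate
8 | 4-(tert-butyldimethylsilyloxy)benzaldehyde | O=Cc1ccc(O[Si](C)(C)C(C)(C)C)cc1 | starting material
9 | lithium 3-[2,6-bis(allyloxy)-4-methoxyphenyl]-1-[4-(tert-butyldimethylsilyloxy)phenyl]-3-oxopropan-1-olate (racemic) | [Li+].[O-]C(CC(=O)c1c(OCC=C)cc(OC)cc1OCC=C)c1ccc(O[Si](C)(C)C(C)(C)C)cc1 | intermediate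
10 | 3-[2,6-bis(allyloxy)-4-methoxyphenyl]-1-[4-(tert-butyldimethylsilyloxy)phenyl]-3-oxopropyl methanesulfonate (racemic) | CS(=O)(=O)OC(CC(=O)c1c(OCC=C)cc(OC)cc1OCC=C)c1ccc(O[Si](C)(C)C(C)(C)C)cc1 | intermediate
11 | (E)-1-[2,6-bis(allyloxy)-4-methoxyphenyl]-3-[4-(tert-butyldimethylsilyloxy)phenyl]prop-2-en-1-one | O=C(/C=C/c1ccc(O[Si](C)(C)C(C)(C)C)cc1)c1c(OCC=C)cc(OC)cc1OCC=C | intermediate
12 | chlorobis(cyclopentadienyl){(1E,4S)-6-[4-(tert-butyldimethylsilyloxy)phenyl]-4-(triethylsilyloxy)hex-1-en-1-yl}zirconium | Cl[Zr](/C=C/C[C@@H](O[Si](CC)(CC)CC)CCc1ccc(O[Si](C)(C)C(C)(C)C)cc1)(C1C=CC=C1)C1C=CC=C1 | intermediate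
13 | (3R,4E,7S)-1-[2,6-bis(allyloxy)-4-methoxyphenyl]-3,9-bis[4-(tert-butyldimethylsilyloxy)phenyl]-7-(triethylsilyloxy)non-4-en-1-one | O=C(C[C@H](/C=C/C[C@@H](O[Si](CC)(CC)CC)CCc1ccc(O[Si](C)(C)C(C)(C)C)cc1)c1ccc(O[Si](C)(C)C(C)(C)C)cc1)c1c(OCC=C)cc(OC)cc1OCC=C | intermediate
14 | (1S,3R,4E,7S)-1-[2,6-bis(allyloxy)-4-methoxyphenyl]-3,9-bis[4-(tert-butyldimethylsilyloxy)phenyl]-7-(triethylsilyloxy)non-4-en-1-ol | C=CCOc1cc(OC)cc(OCC=C)c1[C@@H](O)C[C@H](/C=C/C[C@@H](O[Si](CC)(CC)CC)CCc1ccc(O[Si](C)(C)C(C)(C)C)cc1)c1ccc(O[Si](C)(C)C(C)(C)C)cc1 | intermediate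
15 | (1S,3R,4E,7S)-1-[2,6-bis(allyloxy)-4-methoxyphenyl]-1,7-bis(triethylsilyloxy)-3,9-bis[4-(tert-butyldimethylsilyloxy)phenyl]non-4-ene | C=CCOc1cc(OC)cc(OCC=C)c1[C@@H](O[Si](CC)(CC)CC)C[C@H](/C=C/C[C@@H](O[Si](CC)(CC)CC)CCc1ccc(O[Si](C)(C)C(C)(C)C)cc1)c1ccc(O[Si](C)(C)C(C)(C)C)cc1 | intermediate
16 | 5-methoxy-2-R*-benzene-1,3-diol | COc1cc(O)c([C@@H](O[Si](CC)(CC)CC)C[C@H](/C=C/C[C@@H](O[Si](CC)(CC)CC)CCc2ccc(O[Si](C)(C)C(C)(C)C)cc2)c2ccc(O[Si](C)(C)C(C)(C)C)cc2)c(O)c1 | intermediate
17 | 2,4-dihydroxy-6-methoxy-3-R*-benzaldehyde | COc1cc(O)c([C@@H](O[Si](CC)(CC)CC)C[C@H](/C=C/C[C@@H](O[Si](CC)(CC)CC)CCc2ccc(O[Si](C)(C)C(C)(C)C)cc2)c2ccc(O[Si](C)(C)C(C)(C)C)cc2)c(O)c1C=O | intermediate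
18 | 4-(tert-butyldimethylsilyloxy)-2-hydroxy-6-methoxy-3-R*-benzaldehyde | COc1cc(O[Si](C)(C)C(C)(C)C)c([C@@H](O[Si](CC)(CC)CC)C[C@H](/C=C/C[C@@H](O[Si](CC)(CC)CC)CCc2ccc(O[Si](C)(C)C(C)(C)C)cc2)c2ccc(O[Si](C)(C)C(C)(C)C)cc2)c(O)c1C=O | intermediate
19 | tert-butyl(4-ethynylphenoxy)dimethylsilane | C#Cc1ccc(O[Si](C)(C)C(C)(C)C)cc1 | starting material
20 | (E)-1-[4-(tert-butyldimethylsilyloxy)-2-hydroxy-6-methoxy-3-R*-phenyl]-3-[4-(tert-butyldimethylsilyloxy)phenyl]prop-2-en-1-one | COc1cc(O[Si](C)(C)C(C)(C)C)c([C@@H](O[Si](CC)(CC)CC)C[C@H](/C=C/C[C@@H](O[Si](CC)(CC)CC)CCc2ccc(O[Si](C)(C)C(C)(C)C)cc2)c2ccc(O[Si](C)(C)C(C)(C)C)cc2)c(O)c1C(=O)/C=C/c1ccc(O[Si](C)(C)C(C)(C)C)cc1 | intermediate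
21 | (2S)-7-(tert-butyldimethylsilyloxy)-2-[4-(tert-butyldimethylsilyloxy)phenyl]-5-methoxy-8-R*-chroman-4-one | COc1cc(O[Si](C)(C)C(C)(C)C)c([C@@H](O[Si](CC)(CC)CC)C[C@H](/C=C/C[C@@H](O[Si](CC)(CC)CC)CCc2ccc(O[Si](C)(C)C(C)(C)C)cc2)c2ccc(O[Si](C)(C)C(C)(C)C)cc2)c2c1C(=O)C[C@@H](c1ccc(O[Si](C)(C)C(C)(C)C)cc1)O2 | intermediate
22 | (2S)-7-hydroxy-8-[(1S,3R,4E,7S)-1,7-dihydroxy-3,9-bis(4-hydroxyphenyl)non-4-en-1-yl]-2-(4-hydroxyphenyl)-5-methoxychroman-4-one | COc1cc(O)c([C@@H](O)C[C@H](/C=C/C[C@@H](O)CCc2ccc(O)cc2)c2ccc(O)cc2)c2c1C(=O)C[C@@H](c1ccc(O)cc1)O2 | target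

**Step count.** Total: 14 steps. Longest linear sequence: 12 steps (steps 1–4, then 7–14).

**Steps most likely to fail**

1. Step 13. The alkyne may insert the other way round and give the branched enone. The ring may close before the chiral catalyst takes control. Reversible retro-oxa-Michael opening may erode the facial selectivity at C2. Fallback, from 18 and 19 back to 21: only the hydroacylation is run and the chalcone 20 is isolated. It is closed with a catalytic amount of DBU in toluene, without any chiral catalyst, to 21 together with its C2 epimer, (2R)-7-(tert-butyldimethylsilyloxy)-2-[4-(tert-butyldimethylsilyloxy)phenyl]-5-methoxy-8-R*-chroman-4-one F1. The two diastereomers are separated by chromatography. F1 is returned to the chalcone–flavanone equilibrium by brief DBU treatment and recycled, so that material is funnelled to 21.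

2. Step 8. Hydride transfer to the twisted, electron-rich di-ortho-alkoxyaryl ketone may be slow, facial selectivity may be poor, and the allyl groups may be hydroborated. Fallback, from 13 back to 14: 13 is reduced without a chiral reagent (NaBH4, THF/MeOH, 0 °C) to 14 and its C1 epimer, (1R,3R,4E,7S)-1-[2,6-bis(allyloxy)-4-methoxyphenyl]-3,9-bis[4-(tert-butyldimethylsilyloxy)phenyl]-7-(triethylsilyloxy)non-4-en-1-ol F2. The diastereomers are separated on base-washed silica. F2 is reoxidised to 13 with Dess–Martin periodinane/NaHCO3 and reduced again.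

3. Step 11. The magnesium phenoxide of 16 may expel the benzylic silyloxy group (o-quinone methide formation), the electron-rich resorcinol may be oxidised, and a second formylation may occur. Fallback, from 15 back to 17: the fully protected arene is formylated first, by Vilsmeier–Haack reaction (POCl3, DMF, 0 °C; NaOAc aq) at one of its two equivalent ring positions, to give 2,4-bis(allyloxy)-6-methoxy-3-R*-benzaldehyde F3. Both allyl groups are then removed with Pd(PPh3)4/morpholine to reach 17 without passing through 16.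

**Further compounds**

F1 | step 13 | (2R)-7-(tert-butyldimethylsilyloxy)-2-[4-(tert-butyldimethylsilyloxy)phenyl]-5-methoxy-8-R*-chroman-4-one | COc1cc(O[Si](C)(C)C(C)(C)C)c([C@@H](O[Si](CC)(CC)CC)C[C@H](/C=C/C[C@@H](O[Si](CC)(CC)CC)CCc2ccc(O[Si](C)(C)C(C)(C)C)cc2)c2ccc(O[Si](C)(C)C(C)(C)C)cc2)c2c1C(=O)C[C@H](c1ccc(O[Si](C)(C)C(C)(C)C)cc1)O2
F2 | step 8 | (1R,3R,4E,7S)-1-[2,6-bis(allyloxy)-4-methoxyphenyl]-3,9-bis[4-(tert-butyldimethylsilyloxy)phenyl]-7-(triethylsilyloxy)non-4-en-1-ol | C=CCOc1cc(OC)cc(OCC=C)c1[C@H](O)C[C@H](/C=C/C[C@@H](O[Si](CC)(CC)CC)CCc1ccc(O[Si](C)(C)C(C)(C)C)cc1)c1ccc(O[Si](C)(C)C(C)(C)C)cc1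
F3 | step 11 | 2,4-bis(allyloxy)-6-methoxy-3-R*-benzaldehyde | C=CCOc1cc(OC)c(C=O)c(OCC=C)c1[C@@H](O[Si](CC)(CC)CC)C[C@H](/C=C/C[C@@H](O[Si](CC)(CC)CC)CCc1ccc(O[Si](C)(C)C(C)(C)C)cc1)c1ccc(O[Si](C)(C)C(C)(C)C)cc1
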